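**Assumption (one line):** guaiane numbering is used for the skeleton (C1=C10, C3=C4; stereocentres C5, C7, C8), and the target is read as (5R,7R,8S)-guaia-1(10),3-dien-8-yl vanillate = (3aR,5R,6S)-3,8-dimethyl-5-(propan-2-yl)-1,3a,4,5,6,7-hexahydroazulen-6-yl 4-hydroxy-3-methoxybenzoate.

## Retrosynthetic overview

1. Ester C8–O: the C8 alcohol plus O-acetyl-vanilloyl chloride, the acetate being removed in the same pot.
2. Five-membered ring (closed last): ring-closing metathesis between a C1 allyl group and a C5 (E)-but-2-en-2-yl group, giving C3=C4; the allyl group comes from an enal CHO.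
3. Seven-membered ring (closed first): intramolecular aldol condensation of a 1,7-keto-aldehyde (C1 attacks C10), giving the tetrasubstituted C1=C10.
4. C5–C6: convergent copper-mediated syn-SN2′ union of a C6 Grignard reagent (fragment 1, C6–C10; C7/C8 from an Evans syn-aldol) with a (Z)-allylic o-(diphenylphosphanyl)benzoate (fragment 2, C1–C5; carbinol from a CBS reduction).

## Route

**Fragment 1 (C6–C10)**

Step 1
Reactants: 1 (R)-4-benzyloxazolidin-2-one; 2 3-methylbutanoyl chloride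
Product: 3 (R)-4-benzyl-3-(3-methylbutanoyl)oxazolidin-2-one
Conditions: n-BuLi, THF, −78 °C; then 2, −78 → 0 °C
Reagents that add atoms: none
Why: N-acylation of the lithiated Evans oxazolidinone by the acid chloride; no new stereocentre.

Step 2
Reactants: 4 ethyl 2-(2-methyl-1,3-dioxolan-2-yl)acetate (Fructone)
Product: 5 2-(2-methyl-1,3-dioxolan-2-yl)acetaldehyde
Conditions: i-Bu2AlH (1.05 equiv), CH2Cl2, −78 °C; Rochelle salt work-up
Reagents that add atoms: none
Why: partial DIBAL reduction of an ester, which stops at the aldehyde because the tetrahedral aluminium hemiacetal is stable at −78 °C; the ketal is inert.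

Step 3
Reactants: 3 (R)-4-benzyl-3-(3-methylbutanoyl)oxazolidin-2-one; 5 2-(2-methyl-1,3-dioxolan-2-yl)acetaldehyde
Product: 7 (R)-4-benzyl-3-[(2R,3S)-3-hydroxy-4-(2-methyl-1,3-dioxolan-2-yl)-2-(propan-2-yl)butanoyl]oxazolidin-2-one, via dibutylboron (Z)-enolate 6 (not isolated)
Conditions: Bu2BOTf, Et3N, CH2Cl2, −78 → 0 °C; then 5, −78 → 0 °C; pH 7 buffer, MeOH, H2O2
Reagents that add atoms: none
Why: Evans syn-aldol reaction, in which the (Z)-boron enolate reacts through a Zimmerman–Traxler chair on the enolate face away from the benzyl group of the (R)-auxiliary, setting C7 and C8 together as the 2R,3S syn pair.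

Step 4
Reactants: 7 aldol adduct
Product: 8 (R)-4-benzyl-3-[(2R,3S)-3-[(tert-butyldimethylsilyl)oxy]-4-(2-methyl-1,3-dioxolan-2-yl)-2-(propan-2-yl)butanoyl]oxazolidin-2-one
Conditions: TBSOTf, 2,6-lutidine, CH2Cl2, −78 → 0 °C
Reagents that add atoms: tert-butyldimethylsilyl trifluoromethanesulfonate, CC(C)(C)[Si](C)(C)OS(=O)(=O)C(F)(F)F
Why: silyl ether formation on the secondary alcohol under buffered conditions that leave the ketal and both stereocentres untouched and block retro-aldol cleavage.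

Step 5
Reactants: 8 silyl ether imide
Product: 9 (2S,3S)-3-[(tert-butyldimethylsilyl)oxy]-4-(2-methyl-1,3-dioxolan-2-yl)-2-(propan-2-yl)butan-1-ol
Conditions: LiBH4, MeOH (1 equiv), THF, 0 °C
Reagents that add atoms: none
Why: reductive cleavage of the N-acyl oxazolidinone by borohydride gives the C6 primary alcohol without epimerising C7 and returns the auxiliary.

Step 6
Reactants: 9 primary alcohol
Product: 10 tert-butyl{[(2S,3R)-4-iodo-1-(2-methyl-1,3-dioxolan-2-yl)-3-(propan-2-yl)butan-2-yl]oxy}dimethylsilane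
Conditions: I2, PPh3, imidazole, CH2Cl2, 0 → 25 °C
Reagents that add atoms: iodine, II
Why: Appel-type (Garegg–Samuelsson) iodination by SN2 displacement of the oxyphosphonium at the primary carbon; the stereocentres are not involved.

**Fragment 2 (C1–C5)**

Step 7
Reactants: 11 methyl 3,3-dimethoxypropanoate
Product: 12 3,3-dimethoxypropanal
Conditions: i-Bu2AlH (1.05 equiv), CH2Cl2, −78 °C; Rochelle salt work-up; used crude
Reagents that add atoms: none
Why: partial DIBAL reduction of the ester to the aldehyde at low temperature.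

Step 8
Reactants: 12 3,3-dimethoxypropanal; 13 ethyl 2-[bis(2,2,2-trifluoroethoxy)phosphoryl]propanoate
Product: 14 ethyl (2Z)-5,5-dimethoxy-2-methylpent-2-enoate
Conditions: KN(SiMe3)2, 18-crown-6, THF, −78 °C
Reagents that add atoms: none
Why: Still–Gennari variant of the Horner–Wadsworth–Emmons olefination, where the electron-poor phosphonate and dissociated potassium enolate give the kinetic (Z)-trisubstituted enoate.

Step 9
Reactants: 14 (Z)-enoate
Product: 15 (2Z)-N-methoxy-5,5-dimethoxy-N,2-dimethylpent-2-enamide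
Conditions: MeNHOMe·HCl, i-PrMgCl, THF, −20 °C
Reagents that add atoms: N,O-dimethylhydroxylamine hydrochloride, CNOC.Cl
Why: aminolysis of the ester by the chloromagnesium amide (Weinreb amide formation) under conditions that do not isomerise the (Z)-alkene.

Step 10
Reactants: 15 (Z)-Weinreb amide
Product: 16 (3Z)-6,6-dimethoxy-3-methylhex-3-en-2-one
Conditions: MeMgBr, THF, −78 → 0 °C
Reagents that add atoms: methylmagnesium bromide, C[Mg]Br
Why: Weinreb ketone synthesis, in which the chelated tetrahedral intermediate prevents over-addition.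

Step 11
Reactants: 16 (Z)-enone
Product: 17 (2S,3Z)-6,6-dimethoxy-3-methylhex-3-en-2-ol
Conditions: (R)-2-methyl-CBS-oxazaborolidine (0.2 equiv), BH3·SMe2, THF, −30 °C
Reagents that add atoms: none
Why: Corey–Bakshi–Shibata reduction, in which the alkenyl group acts as the large substituent so that the (R)-catalyst delivers hydride to give the (S)-carbinol.

Step 12
Reactants: 17 (S,Z)-allylic alcohol; 18 2-(diphenylphosphanyl)benzoic acid
Product: 19 (2S,3Z)-6,6-dimethoxy-3-methylhex-3-en-2-yl 2-(diphenylphosphanyl)benzoate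
Conditions: DCC, DMAP (cat.), CH2Cl2, 25 °C
Reagents that add atoms: none
Why: Steglich esterification installs the phosphine-bearing directing/leaving group with retention at the carbinol.

**Union and endgame**

Step 13
Reactants: 10 iodide (fragment 1); 19 allylic ester (fragment 2)
Product: 21 tert-butyl{[(2S,3R,5S,6E)-5-(2,2-dimethoxyethyl)-6-methyl-1-(2-methyl-1,3-dioxolan-2-yl)-3-(propan-2-yl)oct-6-en-2-yl]oxy}dimethylsilane, via alkylmagnesium iodide 20 (not isolated)
Conditions: 10, Mg, Et2O, 35 °C; then added slowly to 19, CuBr·SMe2 (0.5 equiv), Et2O, 25 °C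
Reagents that add atoms: none
Why: Grignard formation followed by a phosphine-directed, copper-mediated syn-SN2′ allylic substitution, in which the (Z)-alkene holds the carbinol H in the alkene plane (A(1,3) strain) so that the alkyl group is delivered to C5 on the face of the departing ester, transferring the carbinol chirality to C5 (S in 21, the arrangement that is 5R in the target).

Step 14
Reactants: 21 acetal–ketal
Product: 22 (3S,5R,6S)-3-[(E)-but-2-en-2-yl]-6-[(tert-butyldimethylsilyl)oxy]-8-oxo-5-(propan-2-yl)nonanal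
Conditions: PPTS, acetone/H2O (9:1), 50 °C
Reagents that add atoms: water, O
Why: mild acid hydrolysis of the dimethyl acetal and the dioxolane frees the aldehyde and the methyl ketone, while the secondary silyl ether and the β-stereocentres survive.

Step 15
Reactants: 22 keto-aldehyde
Product: 24 (4S,5R,7R)-7-[(E)-but-2-en-2-yl]-4-[(tert-butyldimethylsilyl)oxy]-2-methyl-5-(propan-2-yl)cyclohept-1-ene-1-carbaldehyde, via β-hydroxy aldehyde 23 (not isolated)
Conditions: Bn2NH·CF3CO2H (0.5 equiv), toluene, 60 °C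
Reagents that add atoms: none
Why: intramolecular aldol condensation, in which the enamine of the unbranched aldehyde (C1) adds to the methyl ketone (C10) and dehydration gives the conjugated tetrasubstituted C1=C10 enal; only seven-membered closure is possible and C5, C7 and C8 are not enolisable positions.

Step 16
Reactants: 24 enal
Product: 25 {(4S,5R,7R)-7-[(E)-but-2-en-2-yl]-4-[(tert-butyldimethylsilyl)oxy]-2-methyl-5-(propan-2-yl)cyclohept-1-en-1-yl}methanol
Conditions: NaBH4, CeCl3·7H2O, MeOH, −20 °C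
Reagents that add atoms: none
Why: Luche reduction gives clean 1,2-reduction of the enal to the primary allylic alcohol.

Step 17
Reactants: 25 allylic alcohol
Product: 26 {[(1S,2R,4R)-5-(bromomethyl)-4-[(E)-but-2-en-2-yl]-6-methyl-2-(propan-2-yl)cyclohept-5-en-1-yl]oxy}(tert-butyl)dimethylsilane
Conditions: CBr4, PPh3, CH2Cl2, 0 °C; used at once
Reagents that add atoms: carbon tetrabromide, BrC(Br)(Br)Br
Why: Appel bromination of the primary allylic alcohol under neutral conditions, leaving the tetrasubstituted alkene in place.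

Step 18
Reactants: 26 allylic bromide
Product: 27 {[(1S,2R,4R)-4-[(E)-but-2-en-2-yl]-6-methyl-5-(prop-2-en-1-yl)-2-(propan-2-yl)cyclohept-5-en-1-yl]oxy}(tert-butyl)dimethylsilane
Conditions: CH2=CHMgBr, Li2CuCl4 (5 mol%), THF, −78 → 0 °C
Reagents that add atoms: vinylmagnesium bromide, C=C[Mg]Br
Why: copper-catalysed (Kochi-type) cross-coupling of the Grignard reagent at the primary allylic carbon, favoured because the alternative SN2′ site is a fully substituted carbon, giving the C2–C3 allyl group.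

Step 19
Reactants: 27 triene
Product: 28 tert-butyl(dimethyl){[(3aR,5R,6S)-3,8-dimethyl-5-(propan-2-yl)-1,3a,4,5,6,7-hexahydroazulen-6-yl]oxy}silane
Conditions: second-generation Grubbs catalyst RuCl2(=CHPh)(PCy3)(H2IMes) (5 mol%), CH2Cl2, 40 °C
Reagents that add atoms: none
Why: ring-closing metathesis, in which the catalyst loads on the terminal allyl alkene and closes onto the trisubstituted butenyl alkene to form the cyclopentene C3=C4 with loss of propene; the tetrasubstituted C1=C10 is inert.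

Step 20
Reactants: 28 bicyclic silyl ether
Product: 29 (3aR,5R,6S)-3,8-dimethyl-5-(propan-2-yl)-1,3a,4,5,6,7-hexahydroazulen-6-ol
Conditions: Bu4NF, THF, 25 °C
Reagents that add atoms: none
Why: fluoride-mediated desilylation frees the C8 alcohol without touching the skipped diene.

Step 21
Reactants: 30 4-hydroxy-3-methoxybenzoic acid (vanillic acid)
Product: 31 4-acetoxy-3-methoxybenzoic acid
Conditions: Ac2O, pyridine, 25 °C; aqueous work-up
Reagents that add atoms: acetic anhydride, CC(=O)OC(C)=O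
Why: acetylation of the phenol; the mixed anhydride at the acid is hydrolysed on work-up.

Step 22
Reactants: 31 4-acetoxy-3-methoxybenzoic acid
Product: 32 4-acetoxy-3-methoxybenzoyl chloride
Conditions: (COCl)2, DMF (cat.), CH2Cl2, 0 → 25 °C
Reagents that add atoms: oxalyl dichloride, O=C(Cl)C(Cl)=O
Why: Vilsmeier-catalysed conversion of the acid to the acid chloride.

Step 23
Reactants: 29 dienol; 32 4-acetoxy-3-methoxybenzoyl chloride
Product: 34 (3aR,5R,6S)-3,8-dimethyl-5-(propan-2-yl)-1,3a,4,5,6,7-hexahydroazulen-6-yl 4-hydroxy-3-methoxybenzoate (target), via O-acetyl ester 33 (not isolated)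
Conditions: Et3N, DMAP (cat.), CH2Cl2, 0 → 25 °C; then pyrrolidine, MeOH, 0 °C
Reagents that add atoms: none
Why: DMAP-catalysed acylation of the C8 alcohol with retention, followed by chemoselective aminolysis of the phenolic acetate, which is far more reactive than the hindered alkyl benzoate.

## Compound list

1 | (R)-4-benzyloxazolidin-2-one | O=C1N[C@H](Cc2ccccc2)CO1 | starting material
2 | 3-methylbutanoyl chloride | CC(C)CC(=O)Cl | starting material
3 | (R)-4-benzyl-3-(3-methylbutanoyl)oxazolidin-2-one | CC(C)CC(=O)N1[C@H](Cc2ccccc2)COC1=O | intermediate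
4 | ethyl 2-(2-methyl-1,3-dioxolan-2-yl)acetate | CCOC(=O)CC1(C)OCCO1 | starting material
5 | 2-(2-methyl-1,3-dioxolan-2-yl)acetaldehyde | O=CCC1(C)OCCO1 | intermediate
6 | (R)-4-benzyl-3-[(1Z)-1-[(dibutylboranyl)oxy]-3-methylbut-1-en-1-yl]oxazolidin-2-one | CC(C)/C=C(\OB(CCCC)CCCC)N1[C@H](Cc2ccccc2)COC1=O | intermediate (not isolated)
7 | (R)-4-benzyl-3-[(2R,3S)-3-hydroxy-4-(2-methyl-1,3-dioxolan-2-yl)-2-(propan-2-yl)butanoyl]oxazolidin-2-one | CC(C)[C@H]([C@@H](O)CC1(C)OCCO1)C(=O)N1[C@H](Cc2ccccc2)COC1=O | intermediate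
8 | (R)-4-benzyl-3-[(2R,3S)-3-[(tert-butyldimethylsilyl)oxy]-4-(2-methyl-1,3-dioxolan-2-yl)-2-(propan-2-yl)butanoyl]oxazolidin-2-one | CC(C)[C@H]([C@@H](O[Si](C)(C)C(C)(C)C)CC1(C)OCCO1)C(=O)N1[C@H](Cc2ccccc2)COC1=O | intermediate
9 | (2S,3S)-3-[(tert-butyldimethylsilyl)oxy]-4-(2-methyl-1,3-dioxolan-2-yl)-2-(propan-2-yl)butan-1-ol | OC[C@H](C(C)C)[C@@H](O[Si](C)(C)C(C)(C)C)CC1(C)OCCO1 | intermediate
10 | tert-butyl{[(2S,3R)-4-iodo-1-(2-methyl-1,3-dioxolan-2-yl)-3-(propan-2-yl)butan-2-yl]oxy}dimethylsilane | IC[C@H](C(C)C)[C@@H](O[Si](C)(C)C(C)(C)C)CC1(C)OCCO1 | intermediate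
11 | methyl 3,3-dimethoxypropanoate | COC(=O)CC(OC)OC | starting material
12 | 3,3-dimethoxypropanal | O=CCC(OC)OC | intermediate
13 | ethyl 2-[bis(2,2,2-trifluoroethoxy)phosphoryl]propanoate | CCOC(=O)C(C)P(=O)(OCC(F)(F)F)OCC(F)(F)F | starting material
14 | ethyl (2Z)-5,5-dimethoxy-2-methylpent-2-enoate | CCOC(=O)/C(C)=C\CC(OC)OC | intermediate
15 | (2Z)-N-methoxy-5,5-dimethoxy-N,2-dimethylpent-2-enamide | CON(C)C(=O)/C(C)=C\CC(OC)OC | intermediate
16 | (3Z)-6,6-dimethoxy-3-methylhex-3-en-2-one | CC(=O)/C(C)=C\CC(OC)OC | intermediate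
17 | (2S,3Z)-6,6-dimethoxy-3-methylhex-3-en-2-ol | C[C@H](O)/C(C)=C\CC(OC)OC | intermediate
18 | 2-(diphenylphosphanyl)benzoic acid | OC(=O)c1ccccc1P(c1ccccc1)c1ccccc1 | starting material
19 | (2S,3Z)-6,6-dimethoxy-3-methylhex-3-en-2-yl 2-(diphenylphosphanyl)benzoate | C[C@H](OC(=O)c1ccccc1P(c1ccccc1)c1ccccc1)/C(C)=C\CC(OC)OC | intermediate
20 | {(2R,3S)-3-[(tert-butyldimethylsilyl)oxy]-4-(2-methyl-1,3-dioxolan-2-yl)-2-(propan-2-yl)butyl}magnesium iodide | I[Mg]C[C@H](C(C)C)[C@@H](O[Si](C)(C)C(C)(C)C)CC1(C)OCCO1 | intermediate (not isolated)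
21 | tert-butyl{[(2S,3R,5S,6E)-5-(2,2-dimethoxyethyl)-6-methyl-1-(2-methyl-1,3-dioxolan-2-yl)-3-(propan-2-yl)oct-6-en-2-yl]oxy}dimethylsilane | COC(OC)C[C@@H](/C(C)=C/C)C[C@H](C(C)C)[C@@H](O[Si](C)(C)C(C)(C)C)CC1(C)OCCO1 | intermediate
22 | (3S,5R,6S)-3-[(E)-but-2-en-2-yl]-6-[(tert-butyldimethylsilyl)oxy]-8-oxo-5-(propan-2-yl)nonanal | O=CC[C@@H](/C(C)=C/C)C[C@H](C(C)C)[C@@H](O[Si](C)(C)C(C)(C)C)CC(C)=O | intermediate
23 | (4S,5R,7S)-7-[(E)-but-2-en-2-yl]-4-[(tert-butyldimethylsilyl)oxy]-2-hydroxy-2-methyl-5-(propan-2-yl)cycloheptane-1-carbaldehyde (mixture at C1 and C2) | O=CC1[C@@H](/C(C)=C/C)C[C@H](C(C)C)[C@@H](O[Si](C)(C)C(C)(C)C)CC1(C)O | intermediate (not isolated)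
24 | (4S,5R,7R)-7-[(E)-but-2-en-2-yl]-4-[(tert-butyldimethylsilyl)oxy]-2-methyl-5-(propan-2-yl)cyclohept-1-ene-1-carbaldehyde | O=CC1=C(C)C[C@H](O[Si](C)(C)C(C)(C)C)[C@@H](C(C)C)C[C@@H]1/C(C)=C/C | intermediate
25 | {(4S,5R,7R)-7-[(E)-but-2-en-2-yl]-4-[(tert-butyldimethylsilyl)oxy]-2-methyl-5-(propan-2-yl)cyclohept-1-en-1-yl}methanol | OCC1=C(C)C[C@H](O[Si](C)(C)C(C)(C)C)[C@@H](C(C)C)C[C@@H]1/C(C)=C/C | intermediate
26 | {[(1S,2R,4R)-5-(bromomethyl)-4-[(E)-but-2-en-2-yl]-6-methyl-2-(propan-2-yl)cyclohept-5-en-1-yl]oxy}(tert-butyl)dimethylsilane | BrCC1=C(C)C[C@H](O[Si](C)(C)C(C)(C)C)[C@@H](C(C)C)C[C@@H]1/C(C)=C/C | intermediate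
27 | {[(1S,2R,4R)-4-[(E)-but-2-en-2-yl]-6-methyl-5-(prop-2-en-1-yl)-2-(propan-2-yl)cyclohept-5-en-1-yl]oxy}(tert-butyl)dimethylsilane | C=CCC1=C(C)C[C@H](O[Si](C)(C)C(C)(C)C)[C@@H](C(C)C)C[C@@H]1/C(C)=C/C | intermediate
28 | tert-butyl(dimethyl){[(3aR,5R,6S)-3,8-dimethyl-5-(propan-2-yl)-1,3a,4,5,6,7-hexahydroazulen-6-yl]oxy}silane | CC(C)(C)[Si](C)(C)O[C@H]1CC(C)=C2CC=C(C)[C@H]2C[C@@H]1C(C)C | intermediate
29 | (3aR,5R,6S)-3,8-dimethyl-5-(propan-2-yl)-1,3a,4,5,6,7-hexahydroazulen-6-ol | O[C@H]1CC(C)=C2CC=C(C)[C@H]2C[C@@H]1C(C)C | intermediate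
30 | 4-hydroxy-3-methoxybenzoic acid | COc1cc(C(=O)O)ccc1O | starting material
31 | 4-acetoxy-3-methoxybenzoic acid | COc1cc(C(=O)O)ccc1OC(C)=O | intermediate
32 | 4-acetoxy-3-methoxybenzoyl chloride | COc1cc(C(=O)Cl)ccc1OC(C)=O | intermediate
33 | (3aR,5R,6S)-3,8-dimethyl-5-(propan-2-yl)-1,3a,4,5,6,7-hexahydroazulen-6-yl 4-acetoxy-3-methoxybenzoate | COc1cc(C(=O)O[C@H]2CC(C)=C3CC=C(C)[C@H]3C[C@@H]2C(C)C)ccc1OC(C)=O | intermediate (not isolated)
34 | (3aR,5R,6S)-3,8-dimethyl-5-(propan-2-yl)-1,3a,4,5,6,7-hexahydroazulen-6-yl 4-hydroxy-3-methoxybenzoate | COc1cc(C(=O)O[C@H]2CC(C)=C3CC=C(C)[C@H]3C[C@@H]2C(C)C)ccc1O | target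

## Step count

Total step count: 23.
Longest linear sequence: 15 steps (7, 8, 9, 10, 11, 12, 13, 14, 15, 16, 17, 18, 19, 20, 23), which is 0.65 of the total. The fragment 1 branch (steps 1 or 2, then 3–6) and the acid chloride branch (steps 21–22) are shorter.

## The three steps most likely to fail, with fallbacks

**Step 13 (fragment union).** The β-branched Grignard reagent may form or add poorly, and the chirality transfer depends on a single reactive conformer of the (Z)-allylic ester. The fallback sets out from iodide 10. Zinc insertion (Zn, LiCl, THF) gives {(2R,3S)-3-[(tert-butyldimethylsilyl)oxy]-4-(2-methyl-1,3-dioxolan-2-yl)-2-(propan-2-yl)butyl}zinc iodide F1. This is joined by a Negishi coupling (Pd(OAc)2, SPhos, THF, 25 °C) to (2S,3E)-4-iodo-3-methylbut-3-en-2-ol F2, itself made from (S)-but-3-yn-2-ol by Cp2ZrCl2-catalysed methylalumination with AlMe3 and iodine quench. The product is the (E)-allylic alcohol (2S,3E,6R,7S)-7-[(tert-butyldimethylsilyl)oxy]-3-methyl-8-(2-methyl-1,3-dioxolan-2-yl)-6-(propan-2-yl)oct-3-en-2-ol F3. A Johnson–Claisen rearrangement (MeC(OEt)3, EtCO2H cat., 140 °C) then transfers the carbinol chirality to C5 through a chair transition state and gives ethyl (3S,5R,6S)-3-[(E)-but-2-en-2-yl]-6-[(tert-butyldimethylsilyl)oxy]-7-(2-methyl-1,3-dioxolan-2-yl)-5-(propan-2-yl)heptanoate F4. i-Bu2AlH at −78 °C gives the aldehyde (3S,5R,6S)-3-[(E)-but-2-en-2-yl]-6-[(tert-butyldimethylsilyl)oxy]-7-(2-methyl-1,3-dioxolan-2-yl)-5-(propan-2-yl)heptanal F5, and PPTS in aqueous acetone removes the ketal to come back to the route at 22.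

**Step 15 (seven-membered aldol condensation).** Enamine addition to a ketone is slow for a seven-membered ring, and the β-silyloxy ketone can eliminate. The fallback sets out from 22. TMSCl, Et3N, DMF at 25 °C (conditions under which a methyl ketone is not silylated) convert the aldehyde alone into its enol ether {[(3S,5R,6S)-3-[(E)-but-2-en-2-yl]-6-[(tert-butyldimethylsilyl)oxy]-8-oxo-5-(propan-2-yl)non-1-en-1-yl]oxy}trimethylsilane F6. TiCl4 in CH2Cl2 at −78 °C then closes the ring by an intramolecular Mukaiyama aldol addition to the β-hydroxy aldehyde 23, now isolated. Dehydration with MsCl, Et3N and then DBU comes back to the route at 24.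

**Step 18 (allyl–vinyl coupling).** The allylic bromide can undergo SN2′ attack, reduction or elimination with the Grignard reagent. The fallback sets out from allylic alcohol 25. ClCO2Me and pyridine give {(4S,5R,7R)-7-[(E)-but-2-en-2-yl]-4-[(tert-butyldimethylsilyl)oxy]-2-methyl-5-(propan-2-yl)cyclohept-1-en-1-yl}methyl methyl carbonate F7. A Stille coupling through the π-allyl palladium complex (Pd2(dba)3, LiCl, tributyl(vinyl)stannane, DMF, 40 °C) attaches the vinyl group at the less hindered terminus and comes back to the route at 27.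

## Further compounds

F1 | step 13 | {(2R,3S)-3-[(tert-butyldimethylsilyl)oxy]-4-(2-methyl-1,3-dioxolan-2-yl)-2-(propan-2-yl)butyl}zinc iodide | I[Zn]C[C@H](C(C)C)[C@@H](O[Si](C)(C)C(C)(C)C)CC1(C)OCCO1
F2 | step 13 | (2S,3E)-4-iodo-3-methylbut-3-en-2-ol | C[C@H](O)/C(C)=C/I
F3 | step 13 | (2S,3E,6R,7S)-7-[(tert-butyldimethylsilyl)oxy]-3-methyl-8-(2-methyl-1,3-dioxolan-2-yl)-6-(propan-2-yl)oct-3-en-2-ol | C[C@H](O)/C(C)=C/C[C@H](C(C)C)[C@@H](O[Si](C)(C)C(C)(C)C)CC1(C)OCCO1
F4 | step 13 | ethyl (3S,5R,6S)-3-[(E)-but-2-en-2-yl]-6-[(tert-butyldimethylsilyl)oxy]-7-(2-methyl-1,3-dioxolan-2-yl)-5-(propan-2-yl)heptanoate | CCOC(=O)C[C@@H](/C(C)=C/C)C[C@H](C(C)C)[C@@H](O[Si](C)(C)C(C)(C)C)CC1(C)OCCO1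
F5 | step 13 | (3S,5R,6S)-3-[(E)-but-2-en-2-yl]-6-[(tert-butyldimethylsilyl)oxy]-7-(2-methyl-1,3-dioxolan-2-yl)-5-(propan-2-yl)heptanal | O=CC[C@@H](/C(C)=C/C)C[C@H](C(C)C)[C@@H](O[Si](C)(C)C(C)(C)C)CC1(C)OCCO1
F6 | step 15 | {[(3S,5R,6S)-3-[(E)-but-2-en-2-yl]-6-[(tert-butyldimethylsilyl)oxy]-8-oxo-5-(propan-2-yl)non-1-en-1-yl]oxy}trimethylsilane | C[Si](C)(C)OC=C[C@@H](/C(C)=C/C)C[C@H](C(C)C)[C@@H](O[Si](C)(C)C(C)(C)C)CC(C)=O
F7 | step 18 | {(4S,5R,7R)-7-[(E)-but-2-en-2-yl]-4-[(tert-butyldimethylsilyl)oxy]-2-methyl-5-(propan-2-yl)cyclohept-1-en-1-yl}methyl methyl carbonate | COC(=O)OCC1=C(C)C[C@H](O[Si](C)(C)C(C)(C)C)[C@@H](C(C)C)C[C@@H]1/C(C)=C/C
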